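**Retrosynthetic overview**
- Target ⇒ benzyl ether (hydrogenolysis) ⇒ 8α,9α-epoxide ester; the trans-8,9-diol comes from acid opening of the epoxide with inversion at C8.
- C6–O ester ⇒ late acylation of the C15 epoxy-diol with 4-(benzyloxy)benzoyl chloride (three steps from 4-bromophenol); the two halves are of nearly equal size.
- Epoxy-diol ⇒ 6-OH-directed epoxidation of jaeschkeanadiol ⇒ isopropyl addition to a trans-fused hydroxy-hydroazulenone.
- Seven-membered ring ⇒ ring-closing metathesis (C8=C9) of an allyl/methallyl diene.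
- Diene ⇒ one-pot union of 3-allylcyclopentenone, Me3Al (Cu-catalysed, sets C1) and 3-methylbut-3-enal (aldol, sets C5 and C6). Ring order: the cyclopentane is bought in as a cyclopentenone; the cycloheptene is closed second.

Assumption/convention (one line): simple commercial organometallics and CO2 are listed as reagents that add atoms, not as numbered compounds; locants C1–C10 are daucane numbering (C1 angular-methyl carbon, C4 isopropyl carbinol, C5 ring-fusion CH, C6 ester carbon, C8 methyl carbinol, C9 secondary carbinol), α = face of H-5, β = face of the angular methyl.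

**Step 1**
Reactants: 1 3-methoxycyclopent-2-en-1-one
Product: 3 3-(prop-2-en-1-yl)cyclopent-2-en-1-one, via 3-methoxy-1-(prop-2-en-1-yl)cyclopent-2-en-1-ol 2 (not isolated)
Conditions: allylMgBr (1.2 equiv), Et2O, 0 °C; then 1 M HCl, 0 °C, short contact
Reagents that add atoms: allylmagnesium bromide, C=CC[Mg]Br
Why: 1,2-addition of the Grignard reagent to the vinylogous ester, then acid hydrolysis with loss of methanol (Stork–Danheiser enone transposition), gives the 3-substituted enone; no stereocentre is formed.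

**Step 2**
Reactants: 4 3-methylbut-3-en-1-ol
Product: 5 3-methylbut-3-enal
Conditions: Dess–Martin periodinane (1.1 equiv), CH2Cl2, 0 °C → rt; used at once as a cold solution
Reagents that add atoms: none
Why: Dess–Martin oxidation converts the primary alcohol to the aldehyde under near-neutral conditions that leave the β,γ-double bond out of conjugation; no stereocentre is formed.

**Step 3**
Reactants: 3 3-(prop-2-en-1-yl)cyclopent-2-en-1-one; 5 3-methylbut-3-enal
Product: 7 (2S,3R)-2-[(1S)-1-hydroxy-3-methylbut-3-en-1-yl]-3-methyl-3-(prop-2-en-1-yl)cyclopentan-1-one, via dimethylaluminium (3R)-3-methyl-3-(prop-2-en-1-yl)cyclopent-1-en-1-olate 6 (not isolated)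
Conditions: Me3Al (2 equiv), Cu(OTf)2 (5 mol %), chiral sulfonate-NHC·Ag precatalyst (2.5 mol %, enantiomer giving R at C1), THF, −78 °C; then 5 (4 equiv), −78 → −50 °C; cold 1 M HCl
Reagents that add atoms: trimethylaluminium, C[Al](C)C
Why: Cu/NHC-catalysed asymmetric conjugate addition sets the quaternary C1 (R) under catalyst control and gives the regiodefined aluminium enolate, whose aldol addition through a closed Zimmerman–Traxler chair takes place anti to the larger allyl group (C5, arms trans) and with the anti topicity of a cyclic E-enolate (C6, S).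

**Step 4**
Reactants: 7 (2S,3R)-2-[(1S)-1-hydroxy-3-methylbut-3-en-1-yl]-3-methyl-3-(prop-2-en-1-yl)cyclopentan-1-one
Product: 8 (3aR,8S,8aS)-8-hydroxy-3a,6-dimethyl-2,3,3a,4,7,8-hexahydroazulen-1(8aH)-one (trans-fused; C4 ketone, 6α-OH, C8=C9 alkene in daucane numbering)
Conditions: Grubbs II (5 mol %), CH2Cl2 (0.005 M), 40 °C
Reagents that add atoms: none
Why: Ring-closing metathesis of the allyl and methallyl olefins closes the seven-membered ring as the trisubstituted C8=C9 alkene, driven by loss of ethene; existing stereocentres are untouched.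

**Step 5**
Reactants: 8 (3aR,8S,8aS)-8-hydroxy-3a,6-dimethyl-2,3,3a,4,7,8-hexahydroazulen-1(8aH)-one
Product: 9 jaeschkeanadiol, (3R,3aS,4S,8aR)-6,8a-dimethyl-3-(propan-2-yl)-1,2,3,3a,4,5,8,8a-octahydroazulene-3,4-diol
Conditions: i-PrMgCl (4 equiv), anhydrous CeCl3 (4 equiv), THF, −78 → 0 °C; cold 0.5 M HCl
Reagents that add atoms: isopropylmagnesium chloride, CC(C)[Mg]Cl
Why: The organocerium reagent (Imamoto conditions) adds 1,2 to the hindered, enolisable ketone without enolisation or reduction, attacking C4 from the α-face opposite the 1,3-related angular methyl and on the side of the chelating C6 alkoxide, which gives the 4β-tertiary alcohol (R).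

**Step 6**
Reactants: 9 jaeschkeanadiol
Product: 10 8α,9α-epoxyjaeschkeanadiol, (1R,4R,5S,6S,8R,9S)-8,9-epoxydaucane-4,6-diol
Conditions: VO(acac)2 (5 mol %), t-BuOOH (1.5 equiv, in decane), CH2Cl2, 0 °C → rt
Reagents that add atoms: tert-butyl hydroperoxide, CC(C)(C)OO
Why: Vanadium-catalysed hydroxyl-directed epoxidation: the homoallylic 6α-OH binds the vanadium peroxide and delivers oxygen to the same (α) face of the C8=C9 alkene, setting C8 (R) and C9 (S).

**Step 7**
Reactants: 11 4-bromophenol
Product: 12 1-(benzyloxy)-4-bromobenzene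
Conditions: BnBr (1.1 equiv), K2CO3, acetone, reflux
Reagents that add atoms: benzyl bromide, BrCc1ccccc1
Why: Williamson ether synthesis protects the phenol so that it survives Grignard formation and the later acylation.

**Step 8**
Reactants: 12 1-(benzyloxy)-4-bromobenzene
Product: 14 4-(benzyloxy)benzoic acid, via [4-(benzyloxy)phenyl]magnesium bromide 13 (not isolated)
Conditions: Mg, I2 (cat.), THF, reflux; then CO2, −20 °C → rt; 1 M HCl
Reagents that add atoms: carbon dioxide, O=C=O
Why: Grignard formation and carboxylation with CO2 installs the carboxyl carbon para to the protected phenol.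

**Step 9**
Reactants: 14 4-(benzyloxy)benzoic acid
Product: 15 4-(benzyloxy)benzoyl chloride
Conditions: (COCl)2 (1.5 equiv), DMF (cat.), CH2Cl2, 0 °C → rt; evaporate
Reagents that add atoms: oxalyl chloride, O=C(Cl)C(Cl)=O
Why: Vilsmeier-catalysed acid chloride formation gives an acylating agent strong enough for the hindered secondary alcohol.

**Step 10**
Reactants: 10 8α,9α-epoxyjaeschkeanadiol; 15 4-(benzyloxy)benzoyl chloride
Product: 16 (1R,4R,5S,6S,8R,9S)-8,9-epoxy-4-hydroxydaucan-6-yl 4-(benzyloxy)benzoate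
Conditions: Et3N (3 equiv), DMAP (0.3 equiv), CH2Cl2, 0 °C → rt
Reagents that add atoms: none
Why: DMAP-catalysed acylation joins the two halves at the secondary 6-OH, leaving the tertiary 4-OH and the base-stable epoxide alone; C6 keeps its configuration because its C–O bond is not broken.

**Step 11**
Reactants: 16 (1R,4R,5S,6S,8R,9S)-8,9-epoxy-4-hydroxydaucan-6-yl 4-(benzyloxy)benzoate
Product: 17 [(3R,3aS,4S,6S,7S,8aR)-3,6,7-trihydroxy-6,8a-dimethyl-3-(propan-2-yl)decahydroazulen-4-yl] 4-(benzyloxy)benzoate
Conditions: HClO4 (0.2 equiv), THF/H2O 3:1, 0 °C → rt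
Reagents that add atoms: water, O
Why: Acid-catalysed epoxide hydrolysis: water attacks the protonated epoxide at the more substituted C8 with inversion, giving 8β-OH (S) while the 9α-oxygen (S) is retained, i.e. the trans-8,9-diol.

**Step 12**
Reactants: 17 [(3R,3aS,4S,6S,7S,8aR)-3,6,7-trihydroxy-6,8a-dimethyl-3-(propan-2-yl)decahydroazulen-4-yl] 4-(benzyloxy)benzoate
Product: 18 [(3R,3aS,4S,6S,7S,8aR)-3,6,7-trihydroxy-6,8a-dimethyl-3-(propan-2-yl)decahydroazulen-4-yl] 4-hydroxybenzoate (CNP0197754.1)
Conditions: H2 (1 atm), 10% Pd/C, EtOAc, rt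
Reagents that add atoms: none
Why: Hydrogenolysis of the benzyl aryl ether frees the phenol; nothing else in the molecule is reducible and no stereocentre is touched.

**Compound list**
1 | 3-methoxycyclopent-2-en-1-one | COC1=CC(=O)CC1 | starting material
2 | 3-methoxy-1-(prop-2-en-1-yl)cyclopent-2-en-1-ol (racemic, as Mg alkoxide, not isolated) | COC1=CC(O)(CC=C)CC1 | intermediate
3 | 3-(prop-2-en-1-yl)cyclopent-2-en-1-one | C=CCC1=CC(=O)CC1 | intermediate
4 | 3-methylbut-3-en-1-ol | CC(=C)CCO | starting material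
5 | 3-methylbut-3-enal | CC(=C)CC=O | intermediate
6 | dimethylaluminium (3R)-3-methyl-3-(prop-2-en-1-yl)cyclopent-1-en-1-olate (not isolated) | C[Al](C)OC1=C[C@@](C)(CC=C)CC1 | intermediate
7 | (2S,3R)-2-[(1S)-1-hydroxy-3-methylbut-3-en-1-yl]-3-methyl-3-(prop-2-en-1-yl)cyclopentan-1-one | O=C1CC[C@](C)(CC=C)[C@H]1[C@@H](O)CC(C)=C | intermediate
8 | (3aR,8S,8aS)-8-hydroxy-3a,6-dimethyl-2,3,3a,4,7,8-hexahydroazulen-1(8aH)-one | O=C1CC[C@]2(C)CC=C(C)C[C@H](O)[C@H]21 | intermediate
9 | jaeschkeanadiol, (3R,3aS,4S,8aR)-6,8a-dimethyl-3-(propan-2-yl)-1,2,3,3a,4,5,8,8a-octahydroazulene-3,4-diol | CC(C)[C@]1(O)CC[C@]2(C)CC=C(C)C[C@H](O)[C@H]21 | intermediate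
10 | 8α,9α-epoxyjaeschkeanadiol, (1R,4R,5S,6S,8R,9S)-8,9-epoxydaucane-4,6-diol | CC(C)[C@]1(O)CC[C@]2(C)C[C@@H]3O[C@]3(C)C[C@H](O)[C@H]21 | intermediate
11 | 4-bromophenol | Oc1ccc(Br)cc1 | starting material
12 | 1-(benzyloxy)-4-bromobenzene | Brc1ccc(OCc2ccccc2)cc1 | intermediate
13 | [4-(benzyloxy)phenyl]magnesium bromide (not isolated) | Br[Mg]c1ccc(OCc2ccccc2)cc1 | intermediate
14 | 4-(benzyloxy)benzoic acid | OC(=O)c1ccc(OCc2ccccc2)cc1 | intermediate
15 | 4-(benzyloxy)benzoyl chloride | ClC(=O)c1ccc(OCc2ccccc2)cc1 | intermediate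
16 | (1R,4R,5S,6S,8R,9S)-8,9-epoxy-4-hydroxydaucan-6-yl 4-(benzyloxy)benzoate | CC(C)[C@]1(O)CC[C@]2(C)C[C@@H]3O[C@]3(C)C[C@H](OC(=O)c4ccc(OCc5ccccc5)cc4)[C@H]21 | intermediate
17 | [(3R,3aS,4S,6S,7S,8aR)-3,6,7-trihydroxy-6,8a-dimethyl-3-(propan-2-yl)decahydroazulen-4-yl] 4-(benzyloxy)benzoate | CC(C)[C@]1(O)CC[C@]2(C)C[C@H](O)[C@@](C)(O)C[C@H](OC(=O)c3ccc(OCc4ccccc4)cc3)[C@H]21 | intermediate
18 | [(3R,3aS,4S,6S,7S,8aR)-3,6,7-trihydroxy-6,8a-dimethyl-3-(propan-2-yl)decahydroazulen-4-yl] 4-hydroxybenzoate | CC(C)[C@]1(O)CC[C@]2(C)C[C@H](O)[C@@](C)(O)C[C@H](OC(=O)c3ccc(O)cc3)[C@H]21 | target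

**Totals**
Total step count: 12.
Longest linear sequence: 8 steps (1 → 3 → 4 → 5 → 6 → 10 → 11 → 12).

**Three steps most likely to fail**

Step 3. The aluminium enolate may react sluggishly, Me3Al may consume the aldehyde, and the discrimination between methyl and allyl on the enolate face, like the anti/syn ratio, may be only moderate; the isomers would have to be separated at 7 or 8. The fallback sets out from 3 and comes back at 7. The same asymmetric methyl addition is run, but the aluminium enolate is quenched with Et3SiOTf and isolated as triethyl{[(3R)-3-methyl-3-(prop-2-en-1-yl)cyclopent-1-en-1-yl]oxy}silane F1, where the ee can be measured. MeLi in THF at 0 °C then cleaves it to lithium (3R)-3-methyl-3-(prop-2-en-1-yl)cyclopent-1-en-1-olate F2. Cooling to −78 °C and adding 5 gives a regiodefined lithium-enolate aldol that delivers 7. This costs one more main-line step.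

Step 5. The ketone is hindered, enolisable and a β-hydroxy ketone, so an isopropyl nucleophile may enolise or reduce it, or retro-aldol may open the ring. The fallback sets out from 8 and comes back at 9. The smaller, less basic sp2 nucleophile isopropenylmagnesium bromide with CeCl3 is added to give (3S,3aS,4S,8aR)-6,8a-dimethyl-3-(prop-1-en-2-yl)-1,2,3,3a,4,5,8,8a-octahydroazulene-3,4-diol F3. Hydrogenation with H2 and RhCl(PPh3)3 then saturates only the 1,1-disubstituted alkene and leaves the trisubstituted ring alkene, giving 9.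

Step 11. The tertiary 4β-OH could capture C8 across the ring in place of water, and a cation-like opening could give C8 epimers or allylic alcohols. The fallback sets out from 16 and comes back at 17. The tertiary hydroxyl is first capped under neutral conditions with N-(trimethylsilyl)imidazole to give the 4-O-trimethylsilyl ether of 16 F4. The same aqueous HClO4 opening at 0 °C then has water as the only nucleophile for C8, and warming to rt in the same pot removes the silyl group to give 17.

**Further compounds**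
F1 | step 3 | triethyl{[(3R)-3-methyl-3-(prop-2-en-1-yl)cyclopent-1-en-1-yl]oxy}silane | CC[Si](CC)(CC)OC1=C[C@@](C)(CC=C)CC1
F2 | step 3 | lithium (3R)-3-methyl-3-(prop-2-en-1-yl)cyclopent-1-en-1-olate | [Li]OC1=C[C@@](C)(CC=C)CC1
F3 | step 5 | (3S,3aS,4S,8aR)-6,8a-dimethyl-3-(prop-1-en-2-yl)-1,2,3,3a,4,5,8,8a-octahydroazulene-3,4-diol | CC(=C)[C@]1(O)CC[C@]2(C)CC=C(C)C[C@H](O)[C@H]21
F4 | step 11 | 4-O-trimethylsilyl ether of 16 | CC(C)[C@]1(O[Si](C)(C)C)CC[C@]2(C)C[C@@H]3O[C@]3(C)C[C@H](OC(=O)c4ccc(OCc5ccccc5)cc4)[C@H]21
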